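**Retrosynthetic overview**

- Feature: in ring A every carbon is substituted except C4, which lies between the oxygen-bearing C3 and C5. C4 is taken as the methyl carbon of a 6-methyl-2-pyranone; pyranone C2 with its carbonyl oxygen becomes C3–O, and pyranone C6 with the ring oxygen becomes C5–O.
- Endgame: target 18 from hydrogenolysis of two benzyl ethers, after mono-O-methylation of the mirror-symmetric resorcinol 16.
- Key disconnection: the C3–C4 bond of ring A, formed by Claisen closure after methoxide opens the fully substituted pyranone 13.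
- Pyranone 13 from B-alkyl Suzuki coupling of pyranonyl triflate 10 with hydroborated 3-methoxystyrene; 10 from 4-hydroxypyranone 9; 9 from triketide ester 8, assembled on methyl acetoacetate by γ-benzylation, α-benzylation and γ-acetylation.
- Ring order: the pyranone ring is closed first (step 4) and is then converted into benzenoid ring A (step 7); the other three arene rings are bought.

Key step: step 7

Remark: ring A is read from the SMILES as 3-OH, 5-OMe, with 3'-OMe on ring B. The target is achiral; 5, 8, 14 and 15 carry only epimerisable or transient stereocentres and are handled as mixtures.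

**Route**

Step 1
Reactants: 1 methyl acetoacetate; 2 4-(benzyloxy)benzyl chloride
Product: 4 methyl 5-[4-(benzyloxy)phenyl]-3-oxopentanoate, via dilithium acetoacetate dianion 3 (not isolated)
Conditions: LDA (2.1 equiv), THF, 0 °C; then 2 (0.95 equiv), 0 °C to rt; aq. HCl
Reagents that add atoms: none
Why: γ-Alkylation of a β-keto ester dianion (Huckin–Weiler): the terminal carbanion is the more basic and more nucleophilic site and should displace the activated benzylic chloride by SN2.

Step 2
Reactants: 4 methyl 5-[4-(benzyloxy)phenyl]-3-oxopentanoate; 2 4-(benzyloxy)benzyl chloride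
Product: 5 methyl 2-[4-(benzyloxy)benzyl]-5-[4-(benzyloxy)phenyl]-3-oxopentanoate (racemic)
Conditions: K2CO3, KI (cat.), acetone, reflux; 2 (0.95 equiv)
Reagents that add atoms: none
Why: Classical α-C-alkylation of a β-keto ester enolate with a benzylic halide (SN2, iodide-assisted); a slight deficit of 2 should hold back double alkylation.

Step 3
Reactants: 5 methyl 2-[4-(benzyloxy)benzyl]-5-[4-(benzyloxy)phenyl]-3-oxopentanoate; 6 N-methoxy-N-methylacetamide
Product: 8 methyl 2,4-bis[4-(benzyloxy)benzyl]-3,5-dioxohexanoate (mixture of diastereomers and enol forms), via dilithium dianion of the keto ester 7 (not isolated)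
Conditions: LDA (2.2 equiv), THF, −78 to 0 °C; then 6, −78 to 0 °C; aq. HCl
Reagents that add atoms: none
Why: γ-Acylation of an α-substituted β-keto ester dianion with a Weinreb amide; the chelated tetrahedral adduct should persist until the quench, so the acidic triketide is not released while dianion is still present.

Step 4
Reactants: 8 methyl 2,4-bis[4-(benzyloxy)benzyl]-3,5-dioxohexanoate
Product: 9 3,5-bis[4-(benzyloxy)benzyl]-4-hydroxy-6-methyl-2H-pyran-2-one
Conditions: DBU, PhMe, 90 °C; then aq. HCl
Reagents that add atoms: none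
Why: Standard lactonisation of a 3,5-dioxo ester: the enol oxygen of the terminal acetyl group attacks the ester (6-exo-trig, loss of methanol) and the product is stabilised as the 4-hydroxy-2-pyranone.

Step 5
Reactants: 9 3,5-bis[4-(benzyloxy)benzyl]-4-hydroxy-6-methyl-2H-pyran-2-one
Product: 10 3,5-bis[4-(benzyloxy)benzyl]-6-methyl-2-oxo-2H-pyran-4-yl trifluoromethanesulfonate
Conditions: Tf2O, Et3N, CH2Cl2, −78 to 0 °C
Reagents that add atoms: trifluoromethanesulfonic anhydride, O=S(=O)(OS(=O)(=O)C(F)(F)F)C(F)(F)F
Why: O-Sulfonylation of the vinylogous acid, as practised on 4-hydroxy-6-methyl-2-pyranone; reaction at the 4-oxygen keeps the 2-pyranone lactone intact and C3 is blocked against C-attack.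

Step 6
Reactants: 10 3,5-bis[4-(benzyloxy)benzyl]-6-methyl-2-oxo-2H-pyran-4-yl trifluoromethanesulfonate; 11 3-methoxystyrene
Product: 13 3,5-bis[4-(benzyloxy)benzyl]-4-[2-(3-methoxyphenyl)ethyl]-6-methyl-2H-pyran-2-one, via B-[2-(3-methoxyphenyl)ethyl]-9-BBN 12 (not isolated)
Conditions: 11, 9-BBN (0.5 M in THF), 0 °C to rt; then 10, Pd(dppf)Cl2 (5 mol%), K3PO4, THF–DMF–H2O (degassed), 50 °C
Reagents that add atoms: none
Why: Anti-Markovnikov hydroboration of the styrene followed by B-alkyl Suzuki–Miyaura coupling; the vinylogous acyl triflate should add readily to zerovalent palladium and the dppf ligand disfavours β-hydride elimination of the alkylpalladium.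

Step 7
Reactants: 13 3,5-bis[4-(benzyloxy)benzyl]-4-[2-(3-methoxyphenyl)ethyl]-6-methyl-2H-pyran-2-one
Product: 16 2,6-bis[4-(benzyloxy)benzyl]-3,5-dihydroxy-3'-methoxybibenzyl, via ring-opened (Z)-keto ester 14 (not isolated), via cyclohexenedione 15 (not isolated)
Conditions: NaOMe (5 equiv), MeOH, reflux, Ar; then aq. HCl
Reagents that add atoms: none
Why: Proposed new method: methoxide adds to the lactone carbonyl of 13 and the acyl–oxygen bond breaks, so the enol lactone unravels to the methyl (Z)-5-oxohex-2-enoate 14, held as its delocalised sodium dienolate. Proton exchange in methanol should give a small share of the methyl ketone enolate, whose CH2 terminus attacks the ester carbonyl in a 6-(enolendo)-exo-trig Claisen closure; this forms the C3–C4 bond of ring A and gives cyclohexenedione 15 after loss of methoxide, and 15 enolises at once to the resorcinol, held as its phenoxide. The closest known reactions are the base-induced openings of 2-pyranones and 4-pyranones that reclose by aldol or Claisen condensation to orcinols and phloroglucinols, and the Claisen cyclisation of 5-oxohexanoates to cyclohexane-1,3-diones. No stereocentre remains, because the single sp3 ring carbon of 14 and 15 becomes aromatic. The step needs the ketone and ester termini on the same side of the C2=C3 alkene of 14, and C-acylation through the less favoured methyl enolate in preference to reclosure to 13 or methanolytic loss of the acetyl group. The tetrasubstituted alkene inherited from the pyranone ring fixes the (Z) geometry, reclosure to 13 is reversible, and irreversible aromatisation to the phenoxide should drain the equilibria towards 16.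

Step 8
Reactants: 16 2,6-bis[4-(benzyloxy)benzyl]-3,5-dihydroxy-3'-methoxybibenzyl
Product: 17 2,6-bis[4-(benzyloxy)benzyl]-3-hydroxy-3',5-dimethoxybibenzyl
Conditions: MeI (0.8 equiv), K2CO3 (1.0 equiv), acetone, rt; recovered 16 resubmitted
Reagents that add atoms: iodomethane, CI
Why: Williamson O-methylation of a phenoxide; the two hydroxyls are equivalent by the mirror plane through C1 and C4, so either gives the same mono-ether, and a deficit of MeI should keep the dimethyl ether low while unreacted 16 is recycled.

Step 9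
Reactants: 17 2,6-bis[4-(benzyloxy)benzyl]-3-hydroxy-3',5-dimethoxybibenzyl
Product: 18 2,6-bis(4-hydroxybenzyl)-3-hydroxy-3',5-dimethoxybibenzyl (target)
Conditions: H2 (1 atm), 10% Pd/C, EtOAc–MeOH, rt
Reagents that add atoms: none
Why: Catalytic hydrogenolysis of aryl benzyl ethers; the aryl methyl ethers, the bibenzyl bridge and the diarylmethane C–C bonds are inert under these conditions.

**Compound list**

1 | methyl acetoacetate | COC(=O)CC(C)=O | starting material
2 | 4-(benzyloxy)benzyl chloride | ClCc1ccc(OCc2ccccc2)cc1 | starting material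
3 | dilithium dianion of methyl acetoacetate | [Li+].[Li+].C=C([O-])C=C([O-])OC | intermediate
4 | methyl 5-[4-(benzyloxy)phenyl]-3-oxopentanoate | COC(=O)CC(=O)CCc1ccc(OCc2ccccc2)cc1 | intermediate
5 | methyl 2-[4-(benzyloxy)benzyl]-5-[4-(benzyloxy)phenyl]-3-oxopentanoate (racemic) | COC(=O)C(Cc1ccc(OCc2ccccc2)cc1)C(=O)CCc1ccc(OCc2ccccc2)cc1 | intermediate
6 | N-methoxy-N-methylacetamide | CC(=O)N(C)OC | starting material
7 | dilithium α,γ-dianion of keto ester 5 | [Li+].[Li+].COC([O-])=C(Cc1ccc(OCc2ccccc2)cc1)C([O-])=CCc1ccc(OCc2ccccc2)cc1 | intermediate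
8 | methyl 2,4-bis[4-(benzyloxy)benzyl]-3,5-dioxohexanoate (diastereomer mixture) | COC(=O)C(Cc1ccc(OCc2ccccc2)cc1)C(=O)C(Cc1ccc(OCc2ccccc2)cc1)C(C)=O | intermediate
9 | 3,5-bis[4-(benzyloxy)benzyl]-4-hydroxy-6-methyl-2H-pyran-2-one | Cc1oc(=O)c(Cc2ccc(OCc3ccccc3)cc2)c(O)c1Cc1ccc(OCc2ccccc2)cc1 | intermediate
10 | 3,5-bis[4-(benzyloxy)benzyl]-6-methyl-2-oxo-2H-pyran-4-yl trifluoromethanesulfonate | Cc1oc(=O)c(Cc2ccc(OCc3ccccc3)cc2)c(OS(=O)(=O)C(F)(F)F)c1Cc1ccc(OCc2ccccc2)cc1 | intermediate
11 | 3-methoxystyrene | C=Cc1cccc(OC)c1 | starting material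
12 | B-[2-(3-methoxyphenyl)ethyl]-9-borabicyclo[3.3.1]nonane | COc1cccc(CCB2C3CCCC2CCC3)c1 | intermediate
13 | 3,5-bis[4-(benzyloxy)benzyl]-4-[2-(3-methoxyphenyl)ethyl]-6-methyl-2H-pyran-2-one | Cc1oc(=O)c(Cc2ccc(OCc3ccccc3)cc2)c(CCc2cccc(OC)c2)c1Cc1ccc(OCc2ccccc2)cc1 | intermediate
14 | methyl (2Z)-2,4-bis[4-(benzyloxy)benzyl]-3-[2-(3-methoxyphenyl)ethyl]-5-oxohex-2-enoate (racemic at C4; present as its sodium dienolate) | COC(=O)/C(Cc1ccc(OCc2ccccc2)cc1)=C(/CCc1cccc(OC)c1)C(Cc1ccc(OCc2ccccc2)cc1)C(C)=O | intermediate
15 | 4,6-bis[4-(benzyloxy)benzyl]-5-[2-(3-methoxyphenyl)ethyl]cyclohex-4-ene-1,3-dione (racemic) | O=C1CC(=O)C(Cc2ccc(OCc3ccccc3)cc2)C(CCc2cccc(OC)c2)=C1Cc1ccc(OCc2ccccc2)cc1 | intermediate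
16 | 2,6-bis[4-(benzyloxy)benzyl]-3,5-dihydroxy-3'-methoxybibenzyl (4,6-bis[4-(benzyloxy)benzyl]-5-[2-(3-methoxyphenyl)ethyl]benzene-1,3-diol) | COc1cccc(CCc2c(Cc3ccc(OCc4ccccc4)cc3)c(O)cc(O)c2Cc2ccc(OCc3ccccc3)cc2)c1 | intermediate
17 | 2,6-bis[4-(benzyloxy)benzyl]-3-hydroxy-3',5-dimethoxybibenzyl | COc1cccc(CCc2c(Cc3ccc(OCc4ccccc4)cc3)c(O)cc(OC)c2Cc2ccc(OCc3ccccc3)cc2)c1 | intermediate
18 | 2,6-bis(4-hydroxybenzyl)-3-hydroxy-3',5-dimethoxybibenzyl | COc1cccc(CCc2c(Cc3ccc(O)cc3)c(O)cc(OC)c2Cc2ccc(O)cc2)c1 | target

**Step count**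

Total steps: 9. Longest linear sequence: 9 steps (1 to 18; 3-methoxystyrene enters in situ in step 6).

**Steps most likely to fail**

1. Step 7 (proposed new method). The opened dienolate may reclose to the pyranone faster than the minor methyl enolate is C-acylated, or methoxide may cleave the acetyl group by a retro-Claisen path. The fallback builds ring A on an aromatic core by known reactions; it sets out from 3-methoxystyrene 11 (through its 9-BBN adduct 12) and from chloride 2, and comes back to the route at resorcinol 16. 5-Bromoresorcinol is protected with MOMCl and iPr2NEt in CH2Cl2 as 1-bromo-3,5-bis(methoxymethoxy)benzene F1. B-alkyl Suzuki coupling of F1 with borane 12 (Pd(dppf)Cl2, K3PO4, THF–H2O) should give 3,5-bis(methoxymethoxy)-3'-methoxybibenzyl F2. NBS (2 equiv, MeCN, 0 °C) should brominate the two ring A positions ortho to the chain and para to an oxygen, well ahead of the less activated anisole ring, giving 2,6-dibromo-3,5-bis(methoxymethoxy)-3'-methoxybibenzyl F3. Chloride 2 is converted with zinc dust and LiCl in THF into [4-(benzyloxy)benzyl]zinc chloride F4, and double Negishi coupling of F3 with F4 (Pd(OAc)2, SPhos, THF, 60 °C) should give 2,6-bis[4-(benzyloxy)benzyl]-3,5-bis(methoxymethoxy)-3'-methoxybibenzyl F5. HCl in MeOH then removes both MOM groups to deliver 16.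

2. Step 6. Transmetallation at a triflate flanked on both sides may be slow, leaving time for hydroxide to cleave the triflate back to 9 or open the lactone, and for β-hydride elimination of the alkylpalladium. The fallback replaces the boron reagent and aqueous base with a base-free organozinc; it sets out from triflate 10 and comes back at pyranone 13. 1-(2-Bromoethyl)-3-methoxybenzene is converted with zinc dust and LiCl in THF into [2-(3-methoxyphenyl)ethyl]zinc bromide F6, which is coupled with 10 under Negishi conditions (Pd(OAc)2, SPhos, THF, rt to 50 °C) to give 13.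

3. Step 3. The hindered secondary carbanion of dianion 7 may deprotonate the enolisable amide instead of adding to it, returning 5. The fallback replaces acylation with aldol addition and oxidation; it sets out from keto ester 5 (through dianion 7) and comes back at triketide ester 8. Dianion 7 is treated with acetaldehyde at −78 °C to give methyl 2,4-bis[4-(benzyloxy)benzyl]-5-hydroxy-3-oxohexanoate F7, and the secondary alcohol is oxidised with Dess–Martin periodinane in CH2Cl2 to give 8.

**Further compounds**

F1 | step 7 | 1-bromo-3,5-bis(methoxymethoxy)benzene | COCOc1cc(Br)cc(OCOC)c1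
F2 | step 7 | 3,5-bis(methoxymethoxy)-3'-methoxybibenzyl | COCOc1cc(CCc2cccc(OC)c2)cc(OCOC)c1
F3 | step 7 | 2,6-dibromo-3,5-bis(methoxymethoxy)-3'-methoxybibenzyl | COCOc1cc(OCOC)c(Br)c(CCc2cccc(OC)c2)c1Br
F4 | step 7 | [4-(benzyloxy)benzyl]zinc chloride | Cl[Zn]Cc1ccc(OCc2ccccc2)cc1
F5 | step 7 | 2,6-bis[4-(benzyloxy)benzyl]-3,5-bis(methoxymethoxy)-3'-methoxybibenzyl | COCOc1cc(OCOC)c(Cc2ccc(OCc3ccccc3)cc2)c(CCc2cccc(OC)c2)c1Cc1ccc(OCc2ccccc2)cc1
F6 | step 6 | [2-(3-methoxyphenyl)ethyl]zinc bromide | COc1cccc(CC[Zn]Br)c1
F7 | step 3 | methyl 2,4-bis[4-(benzyloxy)benzyl]-5-hydroxy-3-oxohexanoate (diastereomer mixture) | COC(=O)C(Cc1ccc(OCc2ccccc2)cc1)C(=O)C(Cc1ccc(OCc2ccccc2)cc1)C(C)O
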